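**Retrosynthetic overview**

1. The strategy rests on ring C, a benzene with OH on C1, the ether oxygen to ring B on C2 and the CH2CH2 link to ring D on C4 (para to the OH, meta to the ether oxygen), with C3, C5 and C6 as CH. This is the pattern of a 2,3-dioxygenated buta-1,3-diene (C6–C1–C2–C3) joined to an acyl alkyne (C4–C5).
2. Target ⇐ BBr3 cleavage of three methyl ethers and one silyl ether ⇐ ionic deoxygenation of a ring C aryl benzyl ketone (this gives the ring C–CH2CH2–ring D bridge) ⇐ DDQ dehydrogenation of a cyclohexa-1,4-diene.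
3. Cyclohexadiene ⇐ Diels–Alder reaction of a 2-aryloxy-3-silyloxybuta-1,3-diene with 1-(2,3-dimethoxyphenyl)but-3-yn-2-one, forming C3–C4 and C5–C6.
4. Diene ⇐ O-silylation of an α-aryloxy enone ⇐ Rh2(OAc)4-catalysed O–H insertion of the ring A–ring B phenol into a diazo ketophosphonate, then Horner–Wadsworth–Emmons methylenation; phenol ⇐ Wittig olefination and hydrogenation; ynone ⇐ Weinreb amide of the arylacetic acid.
5. Ring order: rings A, B and D are bought as arenes; ring C is the only ring built (step 8) and is aromatised in step 9.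

Key step: step 8

Remark: the target has no stereocentre and no stereogenic double bond, so no stereocontrol is needed; the phosphonium salt, the benzyloxy aldehyde, the diazo phosphonate and the arylacetic acid are taken as catalogue chemicals.

**Route**

Step 1
Reactants: 1 (3-methoxybenzyl)triphenylphosphonium chloride; 2 4-(benzyloxy)benzaldehyde
Product: 4 1-(benzyloxy)-4-[2-(3-methoxyphenyl)ethenyl]benzene (E/Z mixture), via (3-methoxybenzylidene)triphenylphosphorane 3 (not isolated)
Conditions: KOtBu, THF, 0 °C → rt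
Reagents that add atoms: none
Why: Wittig olefination: KOtBu converts the benzylic phosphonium salt into the semi-stabilised ylide 3, which condenses with the aldehyde, and the E/Z ratio does not matter because the alkene is hydrogenated next.

Step 2
Reactants: 4 1-(benzyloxy)-4-[2-(3-methoxyphenyl)ethenyl]benzene
Product: 5 4-[2-(3-methoxyphenyl)ethyl]phenol
Conditions: H2 (1 atm), 10% Pd/C, EtOAc–EtOH, rt
Reagents that add atoms: none
Why: Catalytic hydrogenation saturates the stilbene double bond and hydrogenolyses the benzyl ether in one operation, leaving the methyl ether and the arenes untouched.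

Step 3
Reactants: 5 4-[2-(3-methoxyphenyl)ethyl]phenol; 6 dimethyl (1-diazo-2-oxopropyl)phosphonate
Product: 7 dimethyl (1-{4-[2-(3-methoxyphenyl)ethyl]phenoxy}-2-oxopropyl)phosphonate (racemic)
Conditions: Rh2(OAc)4 (2 mol%), toluene, 80 °C
Reagents that add atoms: none
Why: Carbenoid O–H insertion: the electrophilic carbenoid that Rh2(OAc)4 generates from 6 is captured by the phenol oxygen (oxonium ylide, then proton shift), which puts the aryloxy group on the carbon that also carries the phosphonate, so the methylene of step 4 can only go there; the new stereocentre is racemic and is removed in step 4.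

Step 4
Reactants: 7 dimethyl (1-{4-[2-(3-methoxyphenyl)ethyl]phenoxy}-2-oxopropyl)phosphonate
Product: 8 3-{4-[2-(3-methoxyphenyl)ethyl]phenoxy}but-3-en-2-one
Conditions: 37% aq. HCHO, K2CO3, THF–H2O, 0 °C → rt
Reagents that add atoms: formaldehyde, C=O
Why: Horner–Wadsworth–Emmons olefination: the doubly activated phosphonate anion forms under carbonate base and olefinates formaldehyde, giving the 1,1-disubstituted α-aryloxy enone with no regiochemical ambiguity.

Step 5
Reactants: 8 3-{4-[2-(3-methoxyphenyl)ethyl]phenoxy}but-3-en-2-one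
Product: 9 tert-butyl[(3-{4-[2-(3-methoxyphenyl)ethyl]phenoxy}buta-1,3-dien-2-yl)oxy]dimethylsilane
Conditions: TBSOTf, Et3N, CH2Cl2, −78 → 0 °C; cold NaHCO3 wash, short basic alumina plug, used at once
Reagents that add atoms: tert-butyldimethylsilyl trifluoromethanesulfonate, CC(C)(C)[Si](C)(C)OS(=O)(=O)C(F)(F)F
Why: Silyl enol ether formation by soft enolisation: the methyl group is the only enolisable position of 8, so O-silylation can only give the cross-conjugated 2-silyloxy diene, as with methyl vinyl ketone.

Step 6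
Reactants: 10 (2,3-dimethoxyphenyl)acetic acid
Product: 12 2-(2,3-dimethoxyphenyl)-N-methoxy-N-methylacetamide, via 2-(2,3-dimethoxyphenyl)-1-(imidazol-1-yl)ethanone 11 (not isolated)
Conditions: CDI, CH2Cl2, rt; then MeNH(OMe)·HCl, rt
Reagents that add atoms: N,O-dimethylhydroxylamine hydrochloride, CNOC.Cl; 1,1'-carbonyldiimidazole, O=C(n1ccnc1)n1ccnc1 (its imidazolyl group is carried only in 11)
Why: Amide coupling through the acyl imidazolide 11 gives the Weinreb amide without an acid chloride that could acylate the electron-rich ring.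

Step 7
Reactants: 12 2-(2,3-dimethoxyphenyl)-N-methoxy-N-methylacetamide
Product: 14 1-(2,3-dimethoxyphenyl)but-3-yn-2-one, via bromomagnesium N-methoxy-N-methyl hemiaminal alkoxide 13 (not isolated)
Conditions: HC≡CMgBr (0.5 M in THF), THF, 0 °C; inverse quench into cold 1 M aq. HCl; used promptly
Reagents that add atoms: ethynylmagnesium bromide, C#C[Mg]Br
Why: Weinreb ketone synthesis: the alkynyl Grignard reagent adds once to give the stable chelate 13, and the inverse acidic quench protonates the released N,O-dimethylhydroxylamine so that it cannot add to the terminal ynone.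

Step 8
Reactants: 9 tert-butyl[(3-{4-[2-(3-methoxyphenyl)ethyl]phenoxy}buta-1,3-dien-2-yl)oxy]dimethylsilane; 14 1-(2,3-dimethoxyphenyl)but-3-yn-2-one
Product: 15 1-(4-{[tert-butyl(dimethyl)silyl]oxy}-5-{4-[2-(3-methoxyphenyl)ethyl]phenoxy}cyclohexa-1,4-dien-1-yl)-2-(2,3-dimethoxyphenyl)ethan-1-one
Conditions: 9 (1.5 equiv), toluene, BHT (cat.), 80 °C, Ar; crude adduct carried on
Reagents that add atoms: none
Why: Normal-electron-demand Diels–Alder reaction: the HOMO of the doubly oxygenated s-cis diene 9 and the LUMO of the acyl alkyne 14 combine in a concerted, asynchronous, suprafacial [4π+2π] event, the closest known reaction type being the cycloaddition of 2-silyloxy- and 2,3-bis(silyloxy)buta-1,3-dienes with alkynyl ketones to give cyclohexa-1,4-dienes that are later oxidised to phenols or catechols. Ring C is closed as a six-membered carbocycle by intermolecular [4+2] annulation in which C3–C4 and C5–C6 form in the same step (C5–C6 leading), the diene supplying C6, C1, C2 and C3 and the alkyne C4 and C5. No stereocentre is created, because every new ring atom is sp2 or a CH2. The selectivity that matters is regiochemical: the acyl-bearing carbon must end para to the silyloxy carbon C1 and meta to the aryloxy carbon C2. This should follow from the different donor strength of the two oxygens, since the lone pair of the aryloxy oxygen is shared with ring B while the silyloxy oxygen donates only into the diene, so the largest HOMO coefficient lies on the CH2 terminus next to the silyloxy carbon (future C6), which bonds to the unsubstituted alkyne terminus carrying the largest LUMO coefficient (future C5). The excess of diene, the neutral medium and the moderate temperature protect the acid-labile silyl enol ether and the base-sensitive benzylic ynone.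

Step 9
Reactants: 15 1-(4-{[tert-butyl(dimethyl)silyl]oxy}-5-{4-[2-(3-methoxyphenyl)ethyl]phenoxy}cyclohexa-1,4-dien-1-yl)-2-(2,3-dimethoxyphenyl)ethan-1-one
Product: 16 1-(4-{[tert-butyl(dimethyl)silyl]oxy}-3-{4-[2-(3-methoxyphenyl)ethyl]phenoxy}phenyl)-2-(2,3-dimethoxyphenyl)ethan-1-one
Conditions: DDQ (1.1 equiv), toluene, 0 °C → rt
Reagents that add atoms: none
Why: Dehydrogenative aromatisation: DDQ abstracts hydride from a doubly allylic CH2 of the 1,4-diene (the cation is stabilised by the enol ether oxygens) and proton loss gives the arene with the silyl ether on C1 and the aryl ether on C2, while the benzylic CH2 groups elsewhere react far more slowly at room temperature.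

Step 10
Reactants: 16 1-(4-{[tert-butyl(dimethyl)silyl]oxy}-3-{4-[2-(3-methoxyphenyl)ethyl]phenoxy}phenyl)-2-(2,3-dimethoxyphenyl)ethan-1-one
Product: 17 tert-butyl(4-[2-(2,3-dimethoxyphenyl)ethyl]-2-{4-[2-(3-methoxyphenyl)ethyl]phenoxy}phenoxy)dimethylsilane
Conditions: Et3SiH (4 equiv), CF3CO2H, CH2Cl2, 0 °C → rt
Reagents that add atoms: none
Why: Ionic hydrogenation: CF3CO2H protonates the electron-rich aryl ketone (para silyloxy donor) and Et3SiH delivers hydride twice, through the carbinol and the benzylic cation, to leave CH2; any stilbene formed by proton loss is reprotonated and reduced to the same product, and partial loss of the silyl group is harmless because step 11 removes it.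

Step 11
Reactants: 17 tert-butyl(4-[2-(2,3-dimethoxyphenyl)ethyl]-2-{4-[2-(3-methoxyphenyl)ethyl]phenoxy}phenoxy)dimethylsilane
Product: 18 3-{2-[4-hydroxy-3-(4-[2-(3-hydroxyphenyl)ethyl]phenoxy)phenyl]ethyl}benzene-1,2-diol (CNP0185459.0)
Conditions: BBr3 (8 equiv), CH2Cl2, −78 °C → rt; then H2O, 0 °C
Reagents that add atoms: none
Why: Lewis-acid ether cleavage: BBr3 coordinates each ether oxygen, bromide removes the three methyl groups and the silyl group, and hydrolysis of the aryl borates releases the four phenols, while the diaryl ether and the two ethylene bridges are inert to BBr3.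

**Compound list**

1 | (3-methoxybenzyl)triphenylphosphonium chloride | COc1cccc(C[P+](c2ccccc2)(c2ccccc2)c2ccccc2)c1.[Cl-] | starting material
2 | 4-(benzyloxy)benzaldehyde | O=Cc1ccc(OCc2ccccc2)cc1 | starting material
3 | (3-methoxybenzylidene)triphenylphosphorane | COc1cccc(C=P(c2ccccc2)(c2ccccc2)c2ccccc2)c1 | intermediate (not isolated)
4 | 1-(benzyloxy)-4-[2-(3-methoxyphenyl)ethenyl]benzene, E/Z mixture | COc1cccc(C=Cc2ccc(OCc3ccccc3)cc2)c1 | intermediate
5 | 4-[2-(3-methoxyphenyl)ethyl]phenol | COc1cccc(CCc2ccc(O)cc2)c1 | intermediate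
6 | dimethyl (1-diazo-2-oxopropyl)phosphonate | COP(=O)(OC)C(=[N+]=[N-])C(C)=O | starting material
7 | dimethyl (1-{4-[2-(3-methoxyphenyl)ethyl]phenoxy}-2-oxopropyl)phosphonate, racemic | COc1cccc(CCc2ccc(OC(C(C)=O)P(=O)(OC)OC)cc2)c1 | intermediate
8 | 3-{4-[2-(3-methoxyphenyl)ethyl]phenoxy}but-3-en-2-one | COc1cccc(CCc2ccc(OC(=C)C(C)=O)cc2)c1 | intermediate
9 | tert-butyl[(3-{4-[2-(3-methoxyphenyl)ethyl]phenoxy}buta-1,3-dien-2-yl)oxy]dimethylsilane | C=C(Oc1ccc(CCc2cccc(OC)c2)cc1)C(=C)O[Si](C)(C)C(C)(C)C | intermediate
10 | (2,3-dimethoxyphenyl)acetic acid | COc1cccc(CC(=O)O)c1OC | starting material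
11 | 2-(2,3-dimethoxyphenyl)-1-(imidazol-1-yl)ethanone | COc1cccc(CC(=O)n2ccnc2)c1OC | intermediate (not isolated)
12 | 2-(2,3-dimethoxyphenyl)-N-methoxy-N-methylacetamide | COc1cccc(CC(=O)N(C)OC)c1OC | intermediate
13 | bromomagnesium N-methoxy-N-methyl hemiaminal alkoxide from 12 and the alkynyl Grignard reagent | COc1cccc(CC(O[Mg]Br)(C#C)N(C)OC)c1OC | intermediate (not isolated)
14 | 1-(2,3-dimethoxyphenyl)but-3-yn-2-one | C#CC(=O)Cc1cccc(OC)c1OC | intermediate
15 | 1-(4-{[tert-butyl(dimethyl)silyl]oxy}-5-{4-[2-(3-methoxyphenyl)ethyl]phenoxy}cyclohexa-1,4-dien-1-yl)-2-(2,3-dimethoxyphenyl)ethan-1-one | COc1cccc(CC(=O)C2=CCC(O[Si](C)(C)C(C)(C)C)=C(Oc3ccc(CCc4cccc(OC)c4)cc3)C2)c1OC | intermediate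
16 | 1-(4-{[tert-butyl(dimethyl)silyl]oxy}-3-{4-[2-(3-methoxyphenyl)ethyl]phenoxy}phenyl)-2-(2,3-dimethoxyphenyl)ethan-1-one | COc1cccc(CC(=O)c2ccc(O[Si](C)(C)C(C)(C)C)c(Oc3ccc(CCc4cccc(OC)c4)cc3)c2)c1OC | intermediate
17 | tert-butyl(4-[2-(2,3-dimethoxyphenyl)ethyl]-2-{4-[2-(3-methoxyphenyl)ethyl]phenoxy}phenoxy)dimethylsilane | COc1cccc(CCc2ccc(O[Si](C)(C)C(C)(C)C)c(Oc3ccc(CCc4cccc(OC)c4)cc3)c2)c1OC | intermediate
18 | 3-{2-[4-hydroxy-3-(4-[2-(3-hydroxyphenyl)ethyl]phenoxy)phenyl]ethyl}benzene-1,2-diol | Oc1cccc(CCc2ccc(Oc3cc(CCc4cccc(O)c4O)ccc3O)cc2)c1 | target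

**Step count**

Total steps: 11. Longest linear sequence: 9 (steps 1–5 and 8–11); the ynone branch (steps 6–7) joins at step 8.

**Steps most likely to fail, with fallbacks**

Step 8. The two oxygen donors of the diene direct in opposite senses, so the cycloaddition may give a mixture of regioisomers that cannot be separated after aromatisation, or the ynone may oligomerise before the diene traps it. The fallback buys ring C as an arene and sets out from phenol 5. Ullmann-type C–O coupling of 5 with 3-bromo-4-methoxybenzaldehyde (CuI, N,N-dimethylglycine, Cs2CO3, dioxane, 90 °C) should give 4-methoxy-3-{4-[2-(3-methoxyphenyl)ethyl]phenoxy}benzaldehyde F1. Separately, 2,3-dimethoxybenzyl alcohol and Ph3P·HBr (MeCN, reflux) should give (2,3-dimethoxybenzyl)triphenylphosphonium bromide F2. KOtBu in THF converts F2 in the flask into (2,3-dimethoxybenzylidene)triphenylphosphorane F3, which with F1 should give 1-(2,3-dimethoxyphenyl)-2-(4-methoxy-3-{4-[2-(3-methoxyphenyl)ethyl]phenoxy}phenyl)ethene F4 as an E/Z mixture. Hydrogenation (H2, 10% Pd/C, EtOAc) should give the tetramethyl ether 1-[2-(2,3-dimethoxyphenyl)ethyl]-4-methoxy-3-{4-[2-(3-methoxyphenyl)ethyl]phenoxy}benzene F5. BBr3 (CH2Cl2, −78 °C → rt) then cleaves all four methyl ethers, and the fallback comes back to the route at target 18.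

Step 4. The acetyl group of 7 may be lost by retro-Claisen cleavage in aqueous carbonate before olefination, or the enone may oligomerise under base as it forms. The fallback sets out from phenol 5 and also makes step 3 unnecessary. O-Alkylation of 5 with chloroacetone (K2CO3, KI cat., acetone, reflux) should give 1-{4-[2-(3-methoxyphenyl)ethyl]phenoxy}propan-2-one F6. Mannich-type α-methylenation under acidic conditions (paraformaldehyde, i-Pr2NH·CF3CO2H, THF, reflux) should then take place at the more readily enolised, oxygen-bearing methylene. The fallback comes back to the route at enone 8.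

Step 7. The liberated N,O-dimethylhydroxylamine may add to the terminal ynone, or the ynone may isomerise through its acidic benzylic CH2 during work-up. The fallback sets out from amide 12 and reaches the ynone by oxidation under neutral, amine-free conditions. Reduction of 12 with i-Bu2AlH (THF, −78 °C) should give 2-(2,3-dimethoxyphenyl)acetaldehyde F7. Addition of HC≡CMgBr (THF, −78 → 0 °C, cold dilute aq. HCl quench) should give racemic 1-(2,3-dimethoxyphenyl)but-3-yn-2-ol F8. Oxidation with Dess–Martin periodinane (CH2Cl2, NaHCO3, 0 °C) then comes back to the route at ynone 14.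

**Further compounds**

F1 | step 8 | 4-methoxy-3-{4-[2-(3-methoxyphenyl)ethyl]phenoxy}benzaldehyde | COc1cccc(CCc2ccc(Oc3cc(C=O)ccc3OC)cc2)c1
F2 | step 8 | (2,3-dimethoxybenzyl)triphenylphosphonium bromide | COc1cccc(C[P+](c2ccccc2)(c2ccccc2)c2ccccc2)c1OC.[Br-]
F3 | step 8 | (2,3-dimethoxybenzylidene)triphenylphosphorane | COc1cccc(C=P(c2ccccc2)(c2ccccc2)c2ccccc2)c1OC
F4 | step 8 | 1-(2,3-dimethoxyphenyl)-2-(4-methoxy-3-{4-[2-(3-methoxyphenyl)ethyl]phenoxy}phenyl)ethene, E/Z mixture | COc1cccc(CCc2ccc(Oc3cc(C=Cc4cccc(OC)c4OC)ccc3OC)cc2)c1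
F5 | step 8 | 1-[2-(2,3-dimethoxyphenyl)ethyl]-4-methoxy-3-{4-[2-(3-methoxyphenyl)ethyl]phenoxy}benzene | COc1cccc(CCc2ccc(Oc3cc(CCc4cccc(OC)c4OC)ccc3OC)cc2)c1
F6 | step 4 | 1-{4-[2-(3-methoxyphenyl)ethyl]phenoxy}propan-2-one | COc1cccc(CCc2ccc(OCC(C)=O)cc2)c1
F7 | step 7 | 2-(2,3-dimethoxyphenyl)acetaldehyde | COc1cccc(CC=O)c1OC
F8 | step 7 | 1-(2,3-dimethoxyphenyl)but-3-yn-2-ol, racemic | COc1cccc(CC(O)C#C)c1OC
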